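## Retrosynthetic overview

1. Target 19 ⇒ lactol 14 + Z-β-iodoacrylate 16. The C4–C5 bond is made by adding a β-metalated acrylate (a homoenolate-type d3 nucleophile at a carbon that is normally the electrophilic Michael terminus) to an aldehyde carbon. The same operation sets C5 and closes the butenolide (ring B), which is formed last.
2. 14 ⇒ homoallylic bromide 8 + propargyl alcohol + glycidol. Alkoxide-directed anti-carbomagnesiation fixes the hydroxymethyl-bearing trisubstituted alkene; glycidol supplies the CH2–CHO unit after periodate cleavage (transient dihydropyran lactol).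
3. 8 ⇒ alkynol 5 by zirconium-catalysed carboalumination and oxirane opening (E-trisubstituted alkene).
4. 5 ⇒ (E)-geranylacetone 1. The cyclohexane (ring A) is formed first, by enantioselective proton-initiated cyclisation with capture by the ketone oxygen (transient dihydropyran enol ether, then hydrolysed).

Assumption: isomerically pure (5E)-geranylacetone is purchased; the (R)-binaphthol acid of step 1 is taken to give the (4aS,8aS) fold and the (S)-sulfonamide ligand of step 8 Si-face addition — if either sense proves opposite, the mirror-image ligand is used.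

## Route

Step 1
Reactants: 1 (5E)-6,10-dimethylundeca-5,9-dien-2-one ((E)-geranylacetone)
Product: 3 4-[(1S,2S)-2-hydroxy-2,6,6-trimethylcyclohexyl]butan-2-one, via enol ether 2 (not isolated)
Conditions: SnCl4 (1.0 equiv), (R)-2-hydroxy-2'-methoxy-1,1'-binaphthyl (1.1 equiv), toluene, −78 °C, 48 h; then 1 M HCl, THF, 0 °C → rt
Reagents that add atoms: water, O
Why: Biomimetic polyene cyclisation with a Lewis-acid-assisted chiral Brønsted acid: enantioface-selective protonation of the terminal alkene, chair-folded anti addition across the E alkene and capture by the ketone oxygen set the ring CH (S) and the C–O carbon (S) with side chain and oxygen trans, and dilute acid then hydrolyses the enol ether.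

Step 2
Reactants: 3 4-[(1S,2S)-2-hydroxy-2,6,6-trimethylcyclohexyl]butan-2-one
Product: 5 (1S,2S)-2-(but-3-yn-1-yl)-1,3,3-trimethylcyclohexan-1-ol, via enol phosphate 4 (not isolated)
Conditions: LDA (2.2 equiv), THF, −78 °C; ClP(O)(OEt)2 (1.05 equiv), −78 °C → rt; LDA (2.5 equiv), −78 °C → rt; aq NH4Cl
Reagents that add atoms: none
Why: Negishi methyl-ketone-to-alkyne conversion: after O-deprotonation, LDA removes a methyl proton kinetically, the terminal enol phosphate forms and LDA-induced β-elimination of phosphate gives the terminal alkyne without touching a stereocentre.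

Step 3
Reactants: 5 (1S,2S)-2-(but-3-yn-1-yl)-1,3,3-trimethylcyclohexan-1-ol
Product: 7 (3E)-6-[(1S,2S)-2-hydroxy-2,6,6-trimethylcyclohexyl]-4-methylhex-3-en-1-ol, via alkenylalane 6 (not isolated)
Conditions: AlMe3 (3.5 equiv), Cp2ZrCl2 (0.3 equiv), CH2Cl2, 0 °C → rt; evaporate; n-BuLi (1.2 equiv), THF/hexane, −78 °C; oxirane (5 equiv), −78 → 0 °C; 1 M HCl
Reagents that add atoms: trimethylaluminium C[Al](C)C; oxirane (ethylene oxide) C1CO1
Why: Zirconium-catalysed Negishi carboalumination adds methyl and aluminium syn and regioselectively across the terminal alkyne, and the derived alanate opens oxirane with retention at the alkenyl carbon, fixing the E-trisubstituted alkene.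

Step 4
Reactants: 7 (3E)-6-[(1S,2S)-2-hydroxy-2,6,6-trimethylcyclohexyl]-4-methylhex-3-en-1-ol
Product: 8 (1S,2S)-2-[(3E)-6-bromo-3-methylhex-3-en-1-yl]-1,3,3-trimethylcyclohexan-1-ol
Conditions: CBr4 (1.2 equiv), PPh3 (1.25 equiv), CH2Cl2, 0 °C
Reagents that add atoms: carbon tetrabromide BrC(Br)(Br)Br
Why: Appel bromination is selective for the primary alcohol; the hindered tertiary alcohol does not react at 0 °C.

Step 5
Reactants: 8 (1S,2S)-2-[(3E)-6-bromo-3-methylhex-3-en-1-yl]-1,3,3-trimethylcyclohexan-1-ol; 9 prop-2-yn-1-ol (propargyl alcohol); 10 (±)-oxiran-2-ylmethanol (glycidol)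
Product: 13 (4Z,8E)-5-(hydroxymethyl)-11-[(1S,2S)-2-hydroxy-2,6,6-trimethylcyclohexyl]-9-methylundeca-4,8-diene-1,2-diol (1:1 epimers at C2), via alkoxide Grignard reagent 11 (not isolated), via alkenylmagnesium chelate 12 (not isolated)
Conditions: 8, i-PrMgCl (1.0 equiv), THF, −20 °C, then Mg turnings, 40 °C; 9 (1.3 equiv) pre-treated with i-PrMgCl (1.3 equiv), CuI (15 mol%), 0 °C → rt, 16 h; 10 (3 equiv) pre-treated with i-PrMgCl (3 equiv, −40 °C), −30 → 0 °C; aq NH4Cl
Reagents that add atoms: none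
Why: With the tertiary OH masked as its magnesium alkoxide, the homoallylic Grignard reagent undergoes copper-catalysed, alkoxide-directed anti-carbomagnesiation of the propargyl alkoxide (alkyl to C2, Mg to C3 in a five-membered chelate), and copper-catalysed opening of glycidol at its CH2 terminus with retention at the alkenyl carbon places CH2OH and the new CH2 cis (4Z); the diol stereocentre is removed in step 6.

Step 6
Reactants: 13 (4Z,8E)-5-(hydroxymethyl)-11-[(1S,2S)-2-hydroxy-2,6,6-trimethylcyclohexyl]-9-methylundeca-4,8-diene-1,2-diol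
Product: 14 5-{(3E)-6-[(1S,2S)-2-hydroxy-2,6,6-trimethylcyclohexyl]-4-methylhex-3-en-1-yl}-3,6-dihydro-2H-pyran-2-ol (anomeric mixture; ring tautomer of the Z-hydroxy aldehyde)
Conditions: NaIO4 (1.5 equiv), THF/pH 7 phosphate buffer, 0 °C
Reagents that add atoms: none
Why: Periodate (Malaprade) cleavage of the terminal 1,2-diol gives the β,γ-unsaturated aldehyde, which the cis allylic hydroxyl traps at once as the six-membered lactol and so protects from conjugation.

Step 7
Reactants: 15 methyl 4-hydroxybut-2-ynoate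
Product: 16 methyl (2Z)-4-hydroxy-3-iodobut-2-enoate
Conditions: LiI (1.3 equiv), AcOH (1.3 equiv), MeCN, 60 °C
Reagents that add atoms: lithium iodide [Li+].[I-]
Why: Anti hydroiodination of the ynoate (iodide conjugate addition, then protonation) gives the Z-β-iodoacrylate with iodine cis to the ester; any E isomer lactonises to 4-iodofuran-2(5H)-one and is removed.

Step 8
Reactants: 14 5-{(3E)-6-[(1S,2S)-2-hydroxy-2,6,6-trimethylcyclohexyl]-4-methylhex-3-en-1-yl}-3,6-dihydro-2H-pyran-2-ol; 16 methyl (2Z)-4-hydroxy-3-iodobut-2-enoate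
Product: 19 (5R)-4-(hydroxymethyl)-5-{(2Z,6E)-3-(hydroxymethyl)-9-[(1S,2S)-2-hydroxy-2,6,6-trimethylcyclohexyl]-7-methylnona-2,6-dien-1-yl}furan-2(5H)-one, via alkenylchromium dichloride 17 (not isolated), via open-chain hydroxy ester 18 (not isolated)
Conditions: 16 (2 equiv), CrCl2 (6 equiv), (S)-N-[2-(4-isopropyl-4,5-dihydro-1,3-oxazol-2-yl)-6-methylphenyl]methanesulfonamide (6.6 equiv), Et3N (6.6 equiv), NiCl2 (5 mol%), THF, rt, 16 h; aq NH4Cl
Reagents that add atoms: none
Why: Nozaki–Hiyama–Kishi alkenylation with lactonisation, used here without protecting groups: zerovalent nickel inserts into the C–I bond, transmetalation to chromium gives the trivalent alkenylchromium (a β-metalated acrylate, i.e. a homoenolate equivalent), which adds chemoselectively to the aldehyde tautomer of the lactol on the Si face under control of the sulfonamide-ligated chromium (C5 = R), and the Z-disposed ester then closes ring B with loss of methanol.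

## Compound list

1 | (5E)-6,10-dimethylundeca-5,9-dien-2-one ((E)-geranylacetone) | CC(=O)CC/C=C(\C)CCC=C(C)C | starting material
2 | (4aS,8aS)-2,5,5,8a-tetramethyl-4a,5,6,7,8,8a-hexahydro-4H-chromene | CC1=CC[C@H]2C(C)(C)CCC[C@]2(C)O1 | intermediate
3 | 4-[(1S,2S)-2-hydroxy-2,6,6-trimethylcyclohexyl]butan-2-one | CC(=O)CC[C@H]1C(C)(C)CCC[C@]1(C)O | intermediate
4 | diethyl 4-[(1S,2S)-2-hydroxy-2,6,6-trimethylcyclohexyl]but-1-en-2-yl phosphate (lithium alkoxide in the flask) | C=C(OP(=O)(OCC)OCC)CC[C@H]1C(C)(C)CCC[C@]1(C)O | intermediate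
5 | (1S,2S)-2-(but-3-yn-1-yl)-1,3,3-trimethylcyclohexan-1-ol | C#CCC[C@H]1C(C)(C)CCC[C@]1(C)O | intermediate
6 | dimethyl[(1E)-4-{(1S,2S)-2-[(dimethylalumanyl)oxy]-2,6,6-trimethylcyclohexyl}-2-methylbut-1-en-1-yl]alumane | C[Al](C)/C=C(\C)CC[C@H]1C(C)(C)CCC[C@]1(C)O[Al](C)C | intermediate
7 | (3E)-6-[(1S,2S)-2-hydroxy-2,6,6-trimethylcyclohexyl]-4-methylhex-3-en-1-ol | C/C(=C\CCO)CC[C@H]1C(C)(C)CCC[C@]1(C)O | intermediate
8 | (1S,2S)-2-[(3E)-6-bromo-3-methylhex-3-en-1-yl]-1,3,3-trimethylcyclohexan-1-ol | C/C(=C\CCBr)CC[C@H]1C(C)(C)CCC[C@]1(C)O | intermediate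
9 | prop-2-yn-1-ol (propargyl alcohol) | C#CCO | starting material
10 | (±)-oxiran-2-ylmethanol (glycidol) | OCC1CO1 | starting material
11 | bromo{(3E)-6-[(1S,2S)-2-(chloromagnesiooxy)-2,6,6-trimethylcyclohexyl]-4-methylhex-3-en-1-yl}magnesium | C/C(=C\CC[Mg]Br)CC[C@H]1C(C)(C)CCC[C@]1(C)O[Mg]Cl | intermediate
12 | 4-{(3E)-6-[(1S,2S)-2-(chloromagnesiooxy)-2,6,6-trimethylcyclohexyl]-4-methylhex-3-en-1-yl}-2,5-dihydro-1,2-oxamagnesole (cyclic Z-alkenylmagnesium alkoxide) | C/C(=C\CCC1=C[Mg]OC1)CC[C@H]1C(C)(C)CCC[C@]1(C)O[Mg]Cl | intermediate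
13 | (4Z,8E)-5-(hydroxymethyl)-11-[(1S,2S)-2-hydroxy-2,6,6-trimethylcyclohexyl]-9-methylundeca-4,8-diene-1,2-diol (C2 epimers) | C/C(=C\CC/C(=C/CC(O)CO)CO)CC[C@H]1C(C)(C)CCC[C@]1(C)O | intermediate
14 | 5-{(3E)-6-[(1S,2S)-2-hydroxy-2,6,6-trimethylcyclohexyl]-4-methylhex-3-en-1-yl}-3,6-dihydro-2H-pyran-2-ol (anomers) | C/C(=C\CCC1=CCC(O)OC1)CC[C@H]1C(C)(C)CCC[C@]1(C)O | intermediate
15 | methyl 4-hydroxybut-2-ynoate | COC(=O)C#CCO | starting material
16 | methyl (2Z)-4-hydroxy-3-iodobut-2-enoate | COC(=O)/C=C(\I)CO | intermediate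
17 | [(2Z)-1-hydroxy-4-methoxy-4-oxobut-2-en-2-yl]chromium dichloride (trivalent chromium; sulfonamide ligand omitted) | COC(=O)/C=C(\[Cr](Cl)Cl)CO | intermediate
18 | methyl (2Z,4R,6Z,10E)-4-hydroxy-3,7-bis(hydroxymethyl)-13-[(1S,2S)-2-hydroxy-2,6,6-trimethylcyclohexyl]-11-methyltrideca-2,6,10-trienoate (chromium alkoxide in the flask) | C/C(=C\CC/C(=C/C[C@@H](O)/C(CO)=C\C(=O)OC)CO)CC[C@H]1C(C)(C)CCC[C@]1(C)O | intermediate
19 | (5R)-4-(hydroxymethyl)-5-{(2Z,6E)-3-(hydroxymethyl)-9-[(1S,2S)-2-hydroxy-2,6,6-trimethylcyclohexyl]-7-methylnona-2,6-dien-1-yl}furan-2(5H)-one | C/C(=C\CC/C(=C/C[C@H]1OC(=O)C=C1CO)CO)CC[C@H]1C(C)(C)CCC[C@]1(C)O | target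

## Step count and risks

Total step count: 8. Longest linear sequence: 7 (steps 1–6, then 8); step 7 is a one-step side branch.

The three steps most likely to fail, each with one fallback:

**Step 8 (fallback sets out from 14 and comes back at 19).** The lactol may release too little aldehyde, or the free hydroxyls may erode ligand control at chromium. The fallback keeps the d3 logic but changes the reagent and splits the event. Me2Zn/ProPhenol-mediated asymmetric addition of methyl propiolate to 14 (its zinc acetylide is the alkynoate homoenolate equivalent; extra Me2Zn holds the hydroxyls as zinc alkoxides; the ProPhenol enantiomer that gives the 4R carbinol is used) gives methyl (4R,6Z,10E)-4-hydroxy-7-(hydroxymethyl)-13-[(1S,2S)-2-hydroxy-2,6,6-trimethylcyclohexyl]-11-methyltrideca-6,10-dien-2-ynoate F1. Syn-carbocupration of the ynoate with the cuprate from [dimethyl(propan-2-yloxy)silyl]methylmagnesium chloride and CuBr·SMe2 (excess, −78 °C) places the carbinol cis to the ester, and lactonisation gives (5R)-4-{[dimethyl(propan-2-yloxy)silyl]methyl}-5-{(2Z,6E)-3-(hydroxymethyl)-9-[(1S,2S)-2-hydroxy-2,6,6-trimethylcyclohexyl]-7-methylnona-2,6-dien-1-yl}furan-2(5H)-one F2. Tamao oxidation of the C–Si bond (H2O2, KF, KHCO3, THF/MeOH) then delivers 19.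

**Step 5 (fallback sets out from 8 and comes back at 14, bypassing 13).** The chelated alkenylmagnesium 12 may not open glycidol cleanly. In that case 12 is quenched with aq NH4Cl to give 2-{(3E)-6-[(1S,2S)-2-hydroxy-2,6,6-trimethylcyclohexyl]-4-methylhex-3-en-1-yl}prop-2-en-1-ol F3. Esterification with but-3-enoic acid (DCC, catalytic DMAP, 0 °C) gives 2-{(3E)-6-[(1S,2S)-2-hydroxy-2,6,6-trimethylcyclohexyl]-4-methylhex-3-en-1-yl}prop-2-en-1-yl but-3-enoate F4. Ring-closing metathesis (second-generation Grubbs catalyst, CH2Cl2, 40 °C) closes the trisubstituted alkene, its geometry enforced by the ring, to give 5-{(3E)-6-[(1S,2S)-2-hydroxy-2,6,6-trimethylcyclohexyl]-4-methylhex-3-en-1-yl}-3,6-dihydro-2H-pyran-2-one F5. Reduction with i-Bu2AlH (CH2Cl2, −78 °C) gives lactol 14.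

**Step 1 (fallback sets out from 1 and comes back at 2, then 3 by the same acid hydrolysis).** The tin-based chiral acid may give insufficient ee with a ketone-terminated diene, and any shortfall would surface as diastereomers after step 8. The fallback replaces reagent control by enzyme control: whole-cell biotransformation of 1 with recombinant squalene–hopene cyclase (E. coli cells expressing the Alicyclobacillus acidocaldarius enzyme, citrate buffer pH 6, detergent, 30–40 °C) should give enol ether 2 in high enantiopurity. No compound outside the list is made (F0).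

## Further compounds

F1 | step 8 | methyl (4R,6Z,10E)-4-hydroxy-7-(hydroxymethyl)-13-[(1S,2S)-2-hydroxy-2,6,6-trimethylcyclohexyl]-11-methyltrideca-6,10-dien-2-ynoate | C/C(=C\CC/C(=C/C[C@@H](O)C#CC(=O)OC)CO)CC[C@H]1C(C)(C)CCC[C@]1(C)O
F2 | step 8 | (5R)-4-{[dimethyl(propan-2-yloxy)silyl]methyl}-5-{(2Z,6E)-3-(hydroxymethyl)-9-[(1S,2S)-2-hydroxy-2,6,6-trimethylcyclohexyl]-7-methylnona-2,6-dien-1-yl}furan-2(5H)-one | C/C(=C\CC/C(=C/C[C@H]1OC(=O)C=C1C[Si](C)(C)OC(C)C)CO)CC[C@H]1C(C)(C)CCC[C@]1(C)O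
F3 | step 5 | 2-{(3E)-6-[(1S,2S)-2-hydroxy-2,6,6-trimethylcyclohexyl]-4-methylhex-3-en-1-yl}prop-2-en-1-ol | C/C(=C\CCC(=C)CO)CC[C@H]1C(C)(C)CCC[C@]1(C)O
F4 | step 5 | 2-{(3E)-6-[(1S,2S)-2-hydroxy-2,6,6-trimethylcyclohexyl]-4-methylhex-3-en-1-yl}prop-2-en-1-yl but-3-enoate | C/C(=C\CCC(=C)COC(=O)CC=C)CC[C@H]1C(C)(C)CCC[C@]1(C)O
F5 | step 5 | 5-{(3E)-6-[(1S,2S)-2-hydroxy-2,6,6-trimethylcyclohexyl]-4-methylhex-3-en-1-yl}-3,6-dihydro-2H-pyran-2-one | C/C(=C\CCC1=CCC(=O)OC1)CC[C@H]1C(C)(C)CCC[C@]1(C)O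
F0 | step 1 | none | none
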